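## The problem

The target 26 is a monocyclic lignan: one tetrahydrofuran (O1, C2, C3, C4, C5) carrying a 3,4-dihydroxyphenyl group at C2, an acetoxymethyl group (C9) at C3 and a 4-hydroxy-3-methoxybenzyl group (through C7') at C4, with C5 an unsubstituted ether CH2. The three contiguous stereocentres are (2S,3R,4R): aryl and C9 trans, C9 and C7' cis. The cis pair is the less stable arrangement and cannot be left to equilibration. C2 and C3 form an aldol-type pair (oxygen on C2, carbon branch on C3) and can be set together, whereas C4 has no heteroatom handle and is best placed under the control of C3. The C2–O1 bond is a benzylic ether of an electron-rich arene, so it ionises under acid and can be hydrogenolysed. The catechol must stay masked to the end, and the primary acetate tolerates neither hydride, organometallics nor strong base, so it has to come late, when C9–OH is the only primary hydroxyl and the phenols are still protected. The two arenes differ and must arrive separately. The enabling feature is that C9–O and C7' are cis and can be tied as a γ-lactone with C7' as carbonyl, which makes C4 its α-carbon, while C5, a lone CH2 on O1, can begin as a methyl ether on the C2 oxygen. A carbenoid at C4 then lies five atoms from the methyl hydrogens, and the ring it closes is fused to the lactone, where only cis is possible.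

## Retrosynthesis

**Phenol unmasking (26 from 25).** The three aryl O–benzyl bonds are cut last, so 26 comes from tri-O-benzyl ether 25. Benzyl is preferred to silyl (amide bases, aryllithium and triethylamine/water lie on the way) and to methyl (not removable beside the guaiacyl methyl ether). The skeleton is no simpler, but no free phenol is carried. The forward reaction must stop before the benzylic C2–O1 bond is touched.

**C7' oxygen and acetate (25 from 24, 23, 22).** The C7'–H bond is traced back to a C7'–O bond (thionocarbonate 24, alcohol 23), and the acetyl group is removed to give diol 22. Putting oxygen back on C7' turns the C7'–aryl bond into a carbonyl addition, more reliable than coupling an sp3 C7' electrophile that sits cis to a neighbouring branch. Diol 22 has one primary and one secondary benzylic hydroxyl, so it can be differentiated. The forward steps need primary-selective acetylation and a deoxygenation that leaves C4 alone, hence a radical one.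

**C7'–aryl bond (22 from 21, then 17 plus 20).** Diol 22 comes from ketone 21, and 21 from addition of aryllithium 20 (from bromide 19, from phenol 18) to bicyclic lactone 17. This is preferred to cutting C4–C7', which would have to set C4 intermolecularly, whereas lactone 17 stores the cis relation of C9 and C7' in a ring. The precursor loses one arene and becomes a compact bicycle holding all three stereocentres. The forward reaction must transfer one aryl group only and must not epimerise C4.

**C4–C5 bond, the key disconnection (17 from 16).** Cutting C4–C5 of 17 gives α-diazo lactone 16, in which C5 is the methyl of a C2 methyl ether. Cutting O1–C5 or O1–C2 instead would need a one-carbon branch on C4 cis to C2, while enolate alkylation next to the C3 branch gives trans. The carbenoid delivers C5 from O1 itself, so cis is automatic. Rings go from two to one and stereocentres from three to two. The forward reaction needs 1,5-insertion to beat 1,2-hydride shift and attack on the arene.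

**Diazo group (16 from 15, from 13).** The C4=N2 unit comes from lactone 13 through trifluoroacetyl lactone 15, because a plain lactone is not acidic enough for direct diazo transfer. The precursor is the simple β-substituted butyrolactone. The forward steps need clean acylation at C4 and mild transfer.

**Lactone (13 from 12, from 9).** The C7'–O bond and the C7' oxidation level are traced to lactol 12 and then to pentenol 9, whose vinyl group is C7' plus one extra carbon. A succinate-type aldol partner with C7' already an ester was rejected, because the aldol hydroxyl at C2 would lactonise onto it and give the wrong ring. The forward cleavage of the alkene must spare the dialkoxyarene.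

**C2–C3 bond (9 from 8, 7, then 3 plus 4).** Alcohol 9 comes from imide 8 (C9–N cut), 8 from aldol 7 (O–CH3 cut, the future C5), and 7 from imide 3 and aldehyde 4 by a syn-aldol. The syn pair maps onto the 2,3-trans ring substituents and places the aryl on the convex face of 17. The precursors are an achiral aldehyde and an acyl oxazolidinone. The forward reaction needs high syn selectivity in the right absolute sense and a methylation that avoids retro-aldol.

**Feedstocks (3 from 1 plus 2; 19 from 18).** Imide 3 is cut at the N–acyl bond to oxazolidinone 1 and acid chloride 2. Bromide 19 is cut at the O–benzyl bond to phenol 18.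

## Roads not taken

**Alternative 1:** The cut is C2–C3 together with O1–C5, C5 being a lactone carbonyl. Aldehyde 4 and the (Z)-2-methoxycarbonyl allylboronate A2 would react under a chiral BINOL-derived phosphoric acid through a chair allylboration, and the borate alkoxide would lactonise to the trans α-methylene lactone A1. Conjugate addition of the guaiacyl group to the exocyclic methylene, reduction of the lactone to the ether, acetate exchange and debenzylation would follow.
- Merits: it is convergent, sets C2 and C3 and closes the ring in one catalytic step, and is clearly shorter than the chosen plan.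
- Weak points: ester-bearing allylboronates with a γ-substituent are sluggish, and their catalytic enantioselective use is far less established than for simple allylboronates.
- C4 is made by protonation α to a carbonyl, and the needed 3,4-cis isomer is the less stable, epimerisable one.
- C5 must be reduced from lactone to ether with a Lewis acid and a silane right beside the ionisable C2–O bond.
- Comparison: the chosen plan is longer. Against that it sets a ring fusion that allows only cis at C4, has C5 at the ether level from the start, and takes its absolute configuration from an auxiliary of predictable sense.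

**Alternative 2:** The cut is C3–C9 and C4–C7' at once. CoBr2(dppp), reduced by Zn with ZnI2 to monovalent cobalt, would join alkyne A5 and the (S)-2-aryl-2,5-dihydrofuran A4 in a [2+2] cycloaddition anti to the aryl group, giving cyclobutene A3. Cleavage of its C9=C7' bond would leave a formyl group on C3 and an aroyl group on C4, cis.
- Merits: it is the shortest assembly of the skeleton, the cis relation comes from a suprafacial cycloaddition, and C9 and C7' emerge already differentiated with the guaiacyl ring attached. In these respects it is better than the chosen plan.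
- Weak points: this cycloaddition is secure mainly for strained alkenes. An allylic ether such as A4 can isomerise or undergo ene-type coupling, and a terminal aryl alkyne can trimerise.
- The regiochemistry (aryl-bearing alkyne carbon to C4) has no clear control element.
- A4 needs its own asymmetric synthesis.
- After cleavage both C3 and C4 are α to carbonyls, so the cis-dicarbonyl can epimerise, and the C7' ketone still has to be deoxygenated.
- Comparison: the chosen plan never makes C3 acidic and concentrates its risk in one step with a fallback.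

**Alternative 3:** The cut is O1–C2, with a C4=C5 enol ether as retron. Sc(OTf)3 would open the C2–C4 bond of cyclopropanecarbaldehyde A7, and the aldehyde oxygen would close on benzylic C2 (Cloke–Wilson ring expansion) to give dihydrofuran A6. Hydrogenation of the enol ether, acetate exchange and debenzylation would follow.
- Merits: all carbons including C7' are in place, C5 is at the ether level, and no late benzylic deoxygenation is needed. Its endgame is shorter and avoids the weakest late steps of the chosen plan.
- Weak points: A7 is a cyclopropane with three contiguous stereocentres, one quaternary, of which only C3 survives the cationic ring opening.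
- One formyl group is a weak acceptor for the ring opening.
- C4 would be set by hydrogenation from the face that carries the C2 aryl group, a facial preference that is not assured.
- The hydrogenation must coexist with benzyl ethers and the C2–O1 bond.
- Comparison: the chosen plan sets C4 by ring fusion and needs only a short auxiliary-based front end.

Key step: step 9

## Route

Assumption: 2 and 4 are taken as purchased (each is one routine step from pent-4-enoic acid or 3,4-dihydroxybenzaldehyde), and the atom labels O1, C2–C5, C9 and C7' of the target ring are used for all intermediates.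

Step 1
Reactants: 1 (S)-4-benzyl-1,3-oxazolidin-2-one; 2 pent-4-enoyl chloride
Product: 3 (S)-4-benzyl-3-(pent-4-enoyl)-1,3-oxazolidin-2-one
Conditions: Et3N, DMAP (10 mol %), CH2Cl2, 0 °C → rt
Reagents that add atoms: none
Why: DMAP-catalysed N-acylation of the oxazolidinone by the acid chloride; no stereocentre is involved.

Step 2
Reactants: 3 (S)-4-benzyl-3-(pent-4-enoyl)-1,3-oxazolidin-2-one; 4 3,4-bis(benzyloxy)benzaldehyde
Product: 7 (S)-4-benzyl-3-[(2S,3S)-2-allyl-3-[3,4-bis(benzyloxy)phenyl]-3-hydroxypropanoyl]-1,3-oxazolidin-2-one, via dibutylboron Z-enolate 5 (not isolated), via dibutylboron aldolate 6 (not isolated)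
Conditions: Bu2BOTf, i-Pr2NEt, CH2Cl2, −78 → 0 °C; 4, −78 → 0 °C; then pH 7 buffer, MeOH, 30% H2O2, 0 °C
Reagents that add atoms: none
Why: Evans syn-aldol: the Z-boron enolate 5 reacts through a chair Zimmerman–Traxler transition state on the face away from the auxiliary benzyl group, setting C2 and C3 as the syn pair in the required absolute sense. Oxidative work-up releases 7 from aldolate 6.

Step 3
Reactants: 7 (S)-4-benzyl-3-[(2S,3S)-2-allyl-3-[3,4-bis(benzyloxy)phenyl]-3-hydroxypropanoyl]-1,3-oxazolidin-2-one
Product: 8 (S)-4-benzyl-3-[(2S,3S)-2-allyl-3-[3,4-bis(benzyloxy)phenyl]-3-methoxypropanoyl]-1,3-oxazolidin-2-one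
Conditions: Me3OBF4, 1,8-bis(dimethylamino)naphthalene, CH2Cl2, 0 °C → rt
Reagents that add atoms: trimethyloxonium tetrafluoroborate, C[O+](C)C.F[B-](F)(F)F
Why: O-alkylation with an oxonium salt buffered by a non-nucleophilic base is the standard etherification of β-hydroxy imides and avoids retro-aldol and epimerisation. The methyl carbon is the future C5.

Step 4
Reactants: 8 (S)-4-benzyl-3-[(2S,3S)-2-allyl-3-[3,4-bis(benzyloxy)phenyl]-3-methoxypropanoyl]-1,3-oxazolidin-2-one
Product: 9 (R)-2-[(S)-[3,4-bis(benzyloxy)phenyl](methoxy)methyl]pent-4-en-1-ol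
Conditions: LiBH4, MeOH (1 equiv), THF, 0 °C
Reagents that add atoms: none
Why: Reductive cleavage of the N-acyl oxazolidinone: hydride attacks the exocyclic carbonyl, the auxiliary is released for recovery and both stereocentres are untouched (the descriptor at C3 changes by priority only).

Step 5
Reactants: 9 (R)-2-[(S)-[3,4-bis(benzyloxy)phenyl](methoxy)methyl]pent-4-en-1-ol
Product: 12 (4R)-4-[(S)-[3,4-bis(benzyloxy)phenyl](methoxy)methyl]tetrahydrofuran-2-ol (both anomers), via triol 10 (not isolated), via hydroxy aldehyde 11 (not isolated)
Conditions: OsO4 (2 mol %), NaIO4, 2,6-lutidine, 1,4-dioxane/H2O 3:1, rt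
Reagents that add atoms: osmium tetroxide, O=[Os](=O)(=O)=O, with sodium periodate, [Na+].[O-]I(=O)(=O)=O, as the stoichiometric oxygen source
Why: Lemieux–Johnson cleavage (catalytic dihydroxylation, then periodate glycol cleavage) is used rather than ozone so that the dialkoxyarene is left alone. Aldehyde 11 closes on the primary hydroxyl to the five-membered lactol.

Step 6
Reactants: 12 (4R)-4-[(S)-[3,4-bis(benzyloxy)phenyl](methoxy)methyl]tetrahydrofuran-2-ol
Product: 13 (R)-4-[(S)-[3,4-bis(benzyloxy)phenyl](methoxy)methyl]dihydrofuran-2(3H)-one
Conditions: (n-Pr4N)RuO4 (5 mol %), N-methylmorpholine N-oxide, 4 Å MS, CH2Cl2, rt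
Reagents that add atoms: none
Why: Perruthenate-catalysed oxidation of a lactol to the lactone under neutral conditions, which leaves the acid-sensitive benzylic methyl ether intact.

Step 7
Reactants: 13 (R)-4-[(S)-[3,4-bis(benzyloxy)phenyl](methoxy)methyl]dihydrofuran-2(3H)-one
Product: 15 (3S,4R)-4-[(S)-[3,4-bis(benzyloxy)phenyl](methoxy)methyl]-3-(trifluoroacetyl)dihydrofuran-2(3H)-one (drawn as the trans keto form; enol expected), via lithium enolate 14 (not isolated)
Conditions: LiN(SiMe3)2, THF, −78 °C; CF3CO2CH2CF3, −78 °C; sat. aq. NH4Cl; used crude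
Reagents that add atoms: 2,2,2-trifluoroethyl trifluoroacetate, O=C(OCC(F)(F)F)C(F)(F)F
Why: Crossed Claisen condensation of the kinetic lactone enolate with an activated trifluoroacetate installs the acyl group that makes C4 acidic enough for diazo transfer. C3 carries no leaving group, so β-elimination is not possible.

Step 8
Reactants: 15 (3S,4R)-4-[(S)-[3,4-bis(benzyloxy)phenyl](methoxy)methyl]-3-(trifluoroacetyl)dihydrofuran-2(3H)-one
Product: 16 (R)-4-[(S)-[3,4-bis(benzyloxy)phenyl](methoxy)methyl]-3-diazodihydrofuran-2(3H)-one
Conditions: MsN3, Et3N, H2O (1 equiv), MeCN, rt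
Reagents that add atoms: methanesulfonyl azide, CS(=O)(=O)N=[N+]=[N-]
Why: Deacylative diazo transfer of the Regitz type: the stabilised enolate adds to the sulfonyl azide and the adduct fragments with loss of the N-sulfonyl trifluoroacetamide, leaving the diazo group on C4.

Step 9
Reactants: 16 (R)-4-[(S)-[3,4-bis(benzyloxy)phenyl](methoxy)methyl]-3-diazodihydrofuran-2(3H)-one
Product: 17 (3aR,4S,6aR)-4-[3,4-bis(benzyloxy)phenyl]tetrahydro-1H,3H-furo[3,4-c]furan-1-one
Conditions: Rh2(cap)4 [dirhodium tetrakis(caprolactamate), cap = C6H10NO] (2 mol %), CH2Cl2, reflux, 16 added over several hours by syringe pump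
Reagents that add atoms: none
Why: The catalyst captures the diazo carbon of 16 and N2 is lost, leaving an electrophilic dirhodium carbenoid at C4. A C–H bond of the methoxy group, made hydridic by the adjacent oxygen lone pair, is then inserted in a concerted, asynchronous three-centre transition state that forms C4–C5 and releases the catalyst. The closest known reaction type is the dirhodium-catalysed 1,5 C–H insertion of α-diazo-γ-butyrolactones into ether C–H bonds to give furofuranones, together with insertions into methyl ether C–H bonds in the diazo ketone series. The tetrahydrofuran closes in the 1,5 mode through a five-membered transition state (C4, C3, C2, O1, C5), and because a bicyclo[3.3.0] system can only be cis-fused the new stereocentre C4 is dictated by C3, with C9 and C7' forced onto one face. C2 and C3 are spectators, and the syn-aldol configuration places the aryl group on the convex face of the forming bicycle, so no strain opposes closure. The step needs chemoselectivity for 1,5-insertion over 1,2-hydride migration from C3 and over attack on the electron-rich aryl ring. In the substrate, C3–H is flanked by two β C–O bonds (C2–OMe and C9–O) that disfavour hydride migration, and three equivalent methoxy C–H bonds are held five atoms from the carbenoid. The carboxamidate ligands make the carbenoid less electrophilic, which is expected to favour the oxygen-activated C–H bond over aromatic substitution, and slow addition suppresses carbene dimerisation.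

Step 10
Reactants: 18 4-bromo-2-methoxyphenol
Product: 19 1-(benzyloxy)-4-bromo-2-methoxybenzene
Conditions: BnBr, K2CO3, DMF, rt
Reagents that add atoms: benzyl bromide, BrCc1ccccc1
Why: Williamson ether synthesis on the phenoxide; the benzyl group matches the other phenol protections so that all three leave together.

Step 11
Reactants: 19 1-(benzyloxy)-4-bromo-2-methoxybenzene; 17 (3aR,4S,6aR)-4-[3,4-bis(benzyloxy)phenyl]tetrahydro-1H,3H-furo[3,4-c]furan-1-one
Product: 21 [4-(benzyloxy)-3-methoxyphenyl][(3R,4R,5S)-5-[3,4-bis(benzyloxy)phenyl]-4-(hydroxymethyl)tetrahydrofuran-3-yl]methanone (in equilibrium with its bicyclic hemiketal), via aryllithium 20 (not isolated)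
Conditions: n-BuLi, THF, −78 °C; then 17, −78 °C; AcOH, −78 °C
Reagents that add atoms: none
Why: Bromine–lithium exchange followed by addition of the aryllithium to the lactone carbonyl forms the C7'–aryl bond. At −78 °C the tetrahedral lithium hemiketal does not collapse, so one aryl group is transferred, and the cold acidic quench gives a product that rests largely as the hemiketal, which protects C4.

Step 12
Reactants: 21 [4-(benzyloxy)-3-methoxyphenyl][(3R,4R,5S)-5-[3,4-bis(benzyloxy)phenyl]-4-(hydroxymethyl)tetrahydrofuran-3-yl]methanone
Product: 22 [(2S,3R,4R)-2-[3,4-bis(benzyloxy)phenyl]-4-[[4-(benzyloxy)-3-methoxyphenyl](hydroxy)methyl]tetrahydrofuran-3-yl]methanol (both carbinol epimers)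
Conditions: NaBH4, THF/MeOH, 0 °C
Reagents that add atoms: none
Why: Borohydride reduction of the aryl ketone through the open form; the new carbinol centre is formed without control, which does not matter because its oxygen is removed in step 15.

Step 13
Reactants: 22 [(2S,3R,4R)-2-[3,4-bis(benzyloxy)phenyl]-4-[[4-(benzyloxy)-3-methoxyphenyl](hydroxy)methyl]tetrahydrofuran-3-yl]methanol
Product: 23 [(2S,3R,4R)-2-[3,4-bis(benzyloxy)phenyl]-4-[[4-(benzyloxy)-3-methoxyphenyl](hydroxy)methyl]tetrahydrofuran-3-yl]methyl acetate
Conditions: AcCl (1.1 equiv), 2,4,6-collidine, CH2Cl2, −78 °C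
Reagents that add atoms: acetyl chloride, CC(=O)Cl
Why: Kinetic acylation with an acid chloride and a hindered pyridine base at low temperature distinguishes the primary C9 hydroxyl from the hindered secondary benzylic one, and the buffered medium avoids ionisation at C7'.

Step 14
Reactants: 23 [(2S,3R,4R)-2-[3,4-bis(benzyloxy)phenyl]-4-[[4-(benzyloxy)-3-methoxyphenyl](hydroxy)methyl]tetrahydrofuran-3-yl]methyl acetate
Product: 24 [(2S,3R,4R)-2-[3,4-bis(benzyloxy)phenyl]-4-[[4-(benzyloxy)-3-methoxyphenyl][(phenoxycarbonothioyl)oxy]methyl]tetrahydrofuran-3-yl]methyl acetate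
Conditions: PhOC(S)Cl, pyridine, DMAP (cat.), CH2Cl2, 0 °C → rt
Reagents that add atoms: O-phenyl chlorothionoformate, ClC(=S)Oc1ccccc1
Why: Thionocarbonate formation, the first stage of a Barton–McCombie deoxygenation, under mild base that leaves the acetate in place.

Step 15
Reactants: 24 [(2S,3R,4R)-2-[3,4-bis(benzyloxy)phenyl]-4-[[4-(benzyloxy)-3-methoxyphenyl][(phenoxycarbonothioyl)oxy]methyl]tetrahydrofuran-3-yl]methyl acetate
Product: 25 [(2S,3R,4R)-4-[4-(benzyloxy)-3-methoxybenzyl]-2-[3,4-bis(benzyloxy)phenyl]tetrahydrofuran-3-yl]methyl acetate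
Conditions: Bu3SnH, AIBN (cat.), toluene, 80 °C
Reagents that add atoms: none
Why: Barton–McCombie deoxygenation: the stannyl radical adds to C=S, β-scission gives a stabilised benzylic radical at C7', and hydrogen transfer from the tin hydride completes the chain. A radical at C7' cannot epimerise C4 and does not disturb the acetate or the ring ether.

Step 16
Reactants: 25 [(2S,3R,4R)-4-[4-(benzyloxy)-3-methoxybenzyl]-2-[3,4-bis(benzyloxy)phenyl]tetrahydrofuran-3-yl]methyl acetate
Product: 26 [(2S,3R,4R)-2-(3,4-dihydroxyphenyl)-4-(4-hydroxy-3-methoxybenzyl)tetrahydrofuran-3-yl]methyl acetate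
Conditions: H2 (1 atm), 10% Pd/C, EtOAc, rt, stopped when 25 and partly debenzylated material are consumed
Reagents that add atoms: none
Why: Catalytic hydrogenolysis of the three aryl benzyl ethers in a neutral, aprotic solvent; aryl benzyl ethers are expected to cleave well before the cyclic benzylic ether, and the acetate is inert.

## Compound list

1 | (S)-4-benzyl-1,3-oxazolidin-2-one | O=C1N[C@@H](Cc2ccccc2)CO1 | starting material
2 | pent-4-enoyl chloride | C=CCCC(=O)Cl | starting material
3 | (S)-4-benzyl-3-(pent-4-enoyl)-1,3-oxazolidin-2-one | C=CCCC(=O)N1[C@@H](Cc2ccccc2)COC1=O | intermediate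
4 | 3,4-bis(benzyloxy)benzaldehyde | O=Cc1ccc(OCc2ccccc2)c(OCc2ccccc2)c1 | starting material
5 | dibutylboron (Z)-enolate of 3 (not isolated) | C=CC/C=C(\OB(CCCC)CCCC)N1[C@@H](Cc2ccccc2)COC1=O | intermediate
6 | dibutylboron aldolate of 7 (not isolated) | O=C(N1[C@@H](Cc2ccccc2)COC1=O)[C@@H](CC=C)[C@H](OB(CCCC)CCCC)c1ccc(OCc2ccccc2)c(OCc2ccccc2)c1 | intermediate
7 | (S)-4-benzyl-3-[(2S,3S)-2-allyl-3-[3,4-bis(benzyloxy)phenyl]-3-hydroxypropanoyl]-1,3-oxazolidin-2-one | O=C(N1[C@@H](Cc2ccccc2)COC1=O)[C@@H](CC=C)[C@H](O)c1ccc(OCc2ccccc2)c(OCc2ccccc2)c1 | intermediate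
8 | (S)-4-benzyl-3-[(2S,3S)-2-allyl-3-[3,4-bis(benzyloxy)phenyl]-3-methoxypropanoyl]-1,3-oxazolidin-2-one | O=C(N1[C@@H](Cc2ccccc2)COC1=O)[C@@H](CC=C)[C@H](OC)c1ccc(OCc2ccccc2)c(OCc2ccccc2)c1 | intermediate
9 | (R)-2-[(S)-[3,4-bis(benzyloxy)phenyl](methoxy)methyl]pent-4-en-1-ol | OC[C@@H](CC=C)[C@H](OC)c1ccc(OCc2ccccc2)c(OCc2ccccc2)c1 | intermediate
10 | (4R)-4-[(S)-[3,4-bis(benzyloxy)phenyl](methoxy)methyl]pentane-1,2,5-triol, both C-2 epimers (not isolated) | OC[C@@H](CC(O)CO)[C@H](OC)c1ccc(OCc2ccccc2)c(OCc2ccccc2)c1 | intermediate
11 | (R)-3-[(S)-[3,4-bis(benzyloxy)phenyl](methoxy)methyl]-4-hydroxybutanal (not isolated) | OC[C@@H](CC=O)[C@H](OC)c1ccc(OCc2ccccc2)c(OCc2ccccc2)c1 | intermediate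
12 | (4R)-4-[(S)-[3,4-bis(benzyloxy)phenyl](methoxy)methyl]tetrahydrofuran-2-ol, both anomers | CO[C@H](c1ccc(OCc2ccccc2)c(OCc2ccccc2)c1)[C@@H]1CC(O)OC1 | intermediate
13 | (R)-4-[(S)-[3,4-bis(benzyloxy)phenyl](methoxy)methyl]dihydrofuran-2(3H)-one | CO[C@H](c1ccc(OCc2ccccc2)c(OCc2ccccc2)c1)[C@@H]1CC(=O)OC1 | intermediate
14 | lithium enolate of 13 (not isolated) | CO[C@H](c1ccc(OCc2ccccc2)c(OCc2ccccc2)c1)[C@@H]1C=C([O-])OC1.[Li+] | intermediate
15 | (3S,4R)-4-[(S)-[3,4-bis(benzyloxy)phenyl](methoxy)methyl]-3-(trifluoroacetyl)dihydrofuran-2(3H)-one (trans keto form drawn) | CO[C@H](c1ccc(OCc2ccccc2)c(OCc2ccccc2)c1)[C@@H]1[C@@H](C(=O)C(F)(F)F)C(=O)OC1 | intermediate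
16 | (R)-4-[(S)-[3,4-bis(benzyloxy)phenyl](methoxy)methyl]-3-diazodihydrofuran-2(3H)-one | CO[C@H](c1ccc(OCc2ccccc2)c(OCc2ccccc2)c1)[C@@H]1C(=[N+]=[N-])C(=O)OC1 | intermediate
17 | (3aR,4S,6aR)-4-[3,4-bis(benzyloxy)phenyl]tetrahydro-1H,3H-furo[3,4-c]furan-1-one | O=C1[C@H]2CO[C@H](c3ccc(OCc4ccccc4)c(OCc4ccccc4)c3)[C@H]2CO1 | intermediate
18 | 4-bromo-2-methoxyphenol | COc1cc(Br)ccc1O | starting material
19 | 1-(benzyloxy)-4-bromo-2-methoxybenzene | COc1cc(Br)ccc1OCc1ccccc1 | intermediate
20 | [4-(benzyloxy)-3-methoxyphenyl]lithium (not isolated) | [Li]c1ccc(OCc2ccccc2)c(OC)c1 | intermediate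
21 | [4-(benzyloxy)-3-methoxyphenyl][(3R,4R,5S)-5-[3,4-bis(benzyloxy)phenyl]-4-(hydroxymethyl)tetrahydrofuran-3-yl]methanone | COc1cc(C(=O)[C@H]2CO[C@H](c3ccc(OCc4ccccc4)c(OCc4ccccc4)c3)[C@H]2CO)ccc1OCc1ccccc1 | intermediate
22 | [(2S,3R,4R)-2-[3,4-bis(benzyloxy)phenyl]-4-[[4-(benzyloxy)-3-methoxyphenyl](hydroxy)methyl]tetrahydrofuran-3-yl]methanol, both carbinol epimers | COc1cc(C(O)[C@H]2CO[C@H](c3ccc(OCc4ccccc4)c(OCc4ccccc4)c3)[C@H]2CO)ccc1OCc1ccccc1 | intermediate
23 | [(2S,3R,4R)-2-[3,4-bis(benzyloxy)phenyl]-4-[[4-(benzyloxy)-3-methoxyphenyl](hydroxy)methyl]tetrahydrofuran-3-yl]methyl acetate | COc1cc(C(O)[C@H]2CO[C@H](c3ccc(OCc4ccccc4)c(OCc4ccccc4)c3)[C@H]2COC(C)=O)ccc1OCc1ccccc1 | intermediate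
24 | [(2S,3R,4R)-2-[3,4-bis(benzyloxy)phenyl]-4-[[4-(benzyloxy)-3-methoxyphenyl][(phenoxycarbonothioyl)oxy]methyl]tetrahydrofuran-3-yl]methyl acetate | COc1cc(C(OC(=S)Oc2ccccc2)[C@H]2CO[C@H](c3ccc(OCc4ccccc4)c(OCc4ccccc4)c3)[C@H]2COC(C)=O)ccc1OCc1ccccc1 | intermediate
25 | [(2S,3R,4R)-4-[4-(benzyloxy)-3-methoxybenzyl]-2-[3,4-bis(benzyloxy)phenyl]tetrahydrofuran-3-yl]methyl acetate | COc1cc(C[C@H]2CO[C@H](c3ccc(OCc4ccccc4)c(OCc4ccccc4)c3)[C@H]2COC(C)=O)ccc1OCc1ccccc1 | intermediate
26 | [(2S,3R,4R)-2-(3,4-dihydroxyphenyl)-4-(4-hydroxy-3-methoxybenzyl)tetrahydrofuran-3-yl]methyl acetate | COc1cc(C[C@H]2CO[C@H](c3ccc(O)c(O)c3)[C@H]2COC(C)=O)ccc1O | target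

## Step count and least certain steps

Total step count: 16. Longest linear sequence: 15 steps (steps 1–9 and 11–16, from 1 to 26); step 10 is a one-step side branch.

**Step 9 (key step).** The carbenoid may be diverted before it reaches the methyl group, by 1,2-hydride migration from C3 or by attack on the electron-rich aryl ring, because a primary C–H bond of a methyl ether is the least reactive ether site and both competitors are also intramolecular. The fallback sets out from 13 and returns at 17, bringing in C5 as a formyl carbon instead of the methyl ether carbon. Claisen formylation of 13 (LiN(SiMe3)2, HCO2Et, THF) should give the hydroxymethylene lactone F1. BF3·OEt2 in CH2Cl2 at low temperature would then ionise the 4-alkoxybenzylic methyl ether, and capture of the cation by the enol oxygen closes O1–C2 to the bicyclic enol ether F2, with the aryl group trans to C9 as the more stable isomer of a reversible closure. Hydrogenation of the C4=C5 bond over Rh/Al2O3 in EtOAc, which spares benzyl ethers, can deliver hydrogen only to the face that gives cis-fused 17. The price is that C2 is re-set under control of C3 instead of being carried from the aldol.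

**Step 11.** Over-addition after collapse of the tetrahedral intermediate, or epimerisation at C4 through the enol of the open keto form, may occur because C4 becomes α to an aryl ketone once the lactone is opened and the trans isomer is the more stable. The fallback sets out from 17 and returns at 22, bypassing 21. Half-reduction of 17 with i-Bu2AlH (CH2Cl2, −78 °C) gives the lactol F3. An excess of the aryl Grignard reagent F4 (from 19 and Mg in THF) then adds to the open hydroxy aldehyde form to give diol 22 directly. No ketone is formed and a second addition is impossible.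

**Step 14 (and with it step 15).** Ionisation of the thionocarbonate may intervene: the 4-alkoxybenzylic C–O bond of 24 carries a good leaving group, so O-to-S rearrangement or elimination toward C4 can compete during acylation or on heating with the tin hydride. The fallback sets out from 23 and returns at 25, bypassing 24. It is an ionic deoxygenation with Et3SiH and BF3·OEt2 in CH2Cl2 at −78 °C, which uses the same ease of ionisation productively. Hydride capture of the benzylic cation must then outrun proton loss from C4, so the silane would be used in large excess at low temperature.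

**Step 16.** Over-reduction may occur by hydrogenolysis of the benzylic C2–O1 bond once the phenols are free, because a 4-hydroxybenzylic ether is itself activated toward Pd and hydrogen. The fallback sets out from 25 and ends at 26. It is a non-reductive debenzylation with BCl3 and pentamethylbenzene as benzyl cation scavenger in CH2Cl2 at −78 °C, conditions that leave alkyl acetates and aryl methyl ethers in place.

## Further compounds

F1 | step 9 | (3E,4R)-4-[(S)-[3,4-bis(benzyloxy)phenyl](methoxy)methyl]-3-(hydroxymethylidene)dihydrofuran-2(3H)-one | CO[C@H](c1ccc(OCc2ccccc2)c(OCc2ccccc2)c1)[C@H]1COC(=O)/C1=C/O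
F2 | step 9 | (3aR,4S)-4-[3,4-bis(benzyloxy)phenyl]-3a,4-dihydro-1H,3H-furo[3,4-c]furan-1-one | O=C1C2=CO[C@H](c3ccc(OCc4ccccc4)c(OCc4ccccc4)c3)[C@H]2CO1
F3 | step 11 | (3aR,4S,6aR)-4-[3,4-bis(benzyloxy)phenyl]tetrahydro-1H,3H-furo[3,4-c]furan-1-ol (both anomers) | OC1[C@H]2CO[C@H](c3ccc(OCc4ccccc4)c(OCc4ccccc4)c3)[C@H]2CO1
F4 | step 11 | [4-(benzyloxy)-3-methoxyphenyl]magnesium bromide | COc1cc([Mg]Br)ccc1OCc1ccccc1
F0 | step 14 | none | none
F0 | step 16 | none | none
A1 | alternative 1 | (4R,5S)-5-[3,4-bis(benzyloxy)phenyl]-4-[[(tert-butyldimethylsilyl)oxy]methyl]-3-methylidenedihydrofuran-2(3H)-one | C=C1C(=O)O[C@H](c2ccc(OCc3ccccc3)c(OCc3ccccc3)c2)[C@H]1CO[Si](C)(C)C(C)(C)C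
A2 | alternative 1 | methyl (Z)-4-[(tert-butyldimethylsilyl)oxy]-2-[(4,4,5,5-tetramethyl-1,3,2-dioxaborolan-2-yl)methyl]but-2-enoate | COC(=O)/C(CB1OC(C)(C)C(C)(C)O1)=C\CO[Si](C)(C)C(C)(C)C
A3 | alternative 2 | (1S,2S,5S)-6-[4-(benzyloxy)-3-methoxyphenyl]-2-[3,4-bis(benzyloxy)phenyl]-3-oxabicyclo[3.2.0]hept-6-ene | C1=C(c3ccc(OCc4ccccc4)c(OC)c3)[C@H]2CO[C@H](c3ccc(OCc4ccccc4)c(OCc4ccccc4)c3)[C@H]21
A4 | alternative 2 | (S)-2-[3,4-bis(benzyloxy)phenyl]-2,5-dihydrofuran | O1[C@H](c2ccc(OCc3ccccc3)c(OCc3ccccc3)c2)C=CC1
A5 | alternative 2 | 1-(benzyloxy)-4-ethynyl-2-methoxybenzene | C#Cc1ccc(OCc2ccccc2)c(OC)c1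
A6 | alternative 3 | [[(2S,3R)-4-[4-(benzyloxy)-3-methoxybenzyl]-2-[3,4-bis(benzyloxy)phenyl]-2,3-dihydrofuran-3-yl]methoxy](tert-butyl)dimethylsilane | COc1cc(CC2=CO[C@H](c3ccc(OCc4ccccc4)c(OCc4ccccc4)c3)[C@H]2CO[Si](C)(C)C(C)(C)C)ccc1OCc1ccccc1
A7 | alternative 3 | 1-[4-(benzyloxy)-3-methoxybenzyl]-2-[3,4-bis(benzyloxy)phenyl]-3-[[(tert-butyldimethylsilyl)oxy]methyl]cyclopropane-1-carbaldehyde (C-3 as drawn; C-1 and C-2 left open because both are planarised in the ring opening) | O=CC1(Cc2ccc(OCc3ccccc3)c(OC)c2)C(c2ccc(OCc3ccccc3)c(OCc3ccccc3)c2)[C@H]1CO[Si](C)(C)C(C)(C)C
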